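**Plan**

1. Retrosynthesis: the acetate and the C12–C13 bond (butenolide) are cut first, then C11–C12 and the C9 carbinol (back to a C9 ketone), then ring A at C2–C3 and at C4–C5. What remains is a ring-B alkenyl triflate carrying a two-carbon ester arm on C10, plus an isobutyrate unit (C3, C4 and both methyls); ring B goes back to 2-methylcyclohexane-1,3-dione and tert-butyl acrylate.
2. Forward: ring B first (C10 made quaternary by Michael addition, then desymmetrised); ring A is annulated in one flask (Pd coupling of an isobutyrate zinc enolate at C5, then Dieckmann closure C2→C3); the C9 side chain follows (methylenation, epoxide, vinyl carbinol, B-alkyl Suzuki coupling).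
3. Enabling feature: in ring A the oxygenated C3 and the gem-dimethyl C4 are the carbonyl and α-carbon of an isobutyrate; C5 adjoins C6H2 and can therefore be the alkenyl triflate carbon of a ring-B ketone; C2 is α to a removable carboxyl.
4. Stereochemistry: C10 by catalytic desymmetrising transfer hydrogenation; C5 by hydrogenation anti to the C10 methyl; C8 by equilibration; C3 by hydride delivery; C9 by α-face epoxidation.
5. C5 is kept sp2 through the annulation on purpose: closing C4 onto a ring-B sp2 C5 from the C1 tether can only give the cis ring fusion.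
6. Helpers: tert-butyl carboxylate on C2 (removed in step 7); the temporary C5 carbinol/triflate and the C5=C6 bond (removed by step 8).

Key step: step 6

Remark: bicyclic compounds are named as decalins with the labdane numbers of the target (ring A C1–C5 and C10, ring B C5–C10, chain C11–C12, butenolide C13–C16); α is the face opposite the C10 methyl.
Assumption: the (S,S)-TsDPEN ruthenium catalyst is taken to reduce the carbonyl that leads to (1S,2S)-4; if the sense of induction is the opposite, the (R,R)-catalyst is used.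

**Route**

Step 1
Reactants: 1 2-methylcyclohexane-1,3-dione; 2 tert-butyl acrylate
Product: 3 tert-butyl 3-(1-methyl-2,6-dioxocyclohexyl)propanoate
Conditions: Et3N (0.2 equiv), MeCN, 60 °C
Reagents that add atoms: none
Why: Michael addition of the dione enolate to the acrylate builds the future C10 as a prochiral quaternary carbon with the C1–C2 arm; the tert-butyl ester cannot lactonise or transesterify with later alkoxides.

Step 2
Reactants: 3 tert-butyl 3-(1-methyl-2,6-dioxocyclohexyl)propanoate
Product: 4 tert-butyl 3-[(1S,2S)-2-hydroxy-1-methyl-6-oxocyclohexyl]propanoate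
Conditions: RuCl(p-cymene)[(S,S)-TsDPEN] (1 mol %), HCO2H/Et3N (5:2), CH2Cl2, 25 °C, stopped at mono-reduction
Reagents that add atoms: none
Why: Noyori-type asymmetric transfer hydrogenation desymmetrises the 2,2-disubstituted 1,3-diketone by reducing one of the two enantiotopic carbonyls, so the configuration of the quaternary carbon (C10) is set by the catalyst; the carbinol centre is temporary.

Step 3
Reactants: 4 tert-butyl 3-[(1S,2S)-2-hydroxy-1-methyl-6-oxocyclohexyl]propanoate
Product: 5 tert-butyl 3-[(1S,2S)-2-hydroxy-1,5-dimethyl-6-oxocyclohexyl]propanoate (both epimers at the new methyl carbon, future C8)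
Conditions: LDA (2.2 equiv), THF, −78 °C; MeI (1.2 equiv), −78 → −30 °C; aq. NH4Cl
Reagents that add atoms: iodomethane, CI
Why: Fráter–Seebach-type dianion alkylation: the alkoxide and the only possible ketone enolate (towards C8, since C10 is quaternary) form and the enolate is C-methylated; enolisation also blocks retro-aldol opening, and the C8 configuration is left open because step 8 equilibrates it.

Step 4
Reactants: 5 tert-butyl 3-[(1S,2S)-2-hydroxy-1,5-dimethyl-6-oxocyclohexyl]propanoate
Product: 6 tert-butyl 3-[(1S)-1,3-dimethyl-2,6-dioxocyclohexyl]propanoate (both C8 epimers)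
Conditions: Dess–Martin periodinane, CH2Cl2, 0 °C → rt
Reagents that add atoms: none
Why: Dess–Martin oxidation of the hindered secondary alcohol returns the 1,3-diketone, now dissymmetric through the C8 methyl, so C10 stays stereogenic and has no pathway for racemisation.

Step 5
Reactants: 6 tert-butyl 3-[(1S)-1,3-dimethyl-2,6-dioxocyclohexyl]propanoate
Product: 7 tert-butyl 3-[(1S)-1,5-dimethyl-6-oxo-2-(trifluoromethylsulfonyloxy)cyclohex-2-en-1-yl]propanoate
Conditions: KHMDS (1.05 equiv), THF, −78 °C; PhNTf2, −78 → 0 °C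
Reagents that add atoms: N-phenylbis(trifluoromethanesulfonimide), O=S(=O)(N(c1ccccc1)S(=O)(=O)C(F)(F)F)C(F)(F)F
Why: kinetic deprotonation should take the less hindered C6 methylene and not the C8 methine, and O-triflation of that enolate gives the C5 alkenyl triflate (regioselective enol triflate formation), the sp2 electrophile for the annulation.

Step 6
Reactants: 7 tert-butyl 3-[(1S)-1,5-dimethyl-6-oxo-2-(trifluoromethylsulfonyloxy)cyclohex-2-en-1-yl]propanoate; 8 methyl 2-bromo-2-methylpropanoate
Product: 11 tert-butyl 4,4,8,10β-tetramethyl-3,9-dioxodecal-5-ene-2-carboxylate, via zinc enolate 9 (not isolated), via coupled diester 10 (not isolated)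
Conditions: 8 (2.5 equiv), Zn dust (TMSCl-activated), THF, rt; then 7, Pd(dba)2 (5 mol %), P(t-Bu)3 (10 mol %), LiCl, THF, 50 °C; then t-BuOK (4 equiv), THF, 0 °C → rt; aq. NH4Cl
Reagents that add atoms: none
Why: Pd(0) inserts into the C5–OTf bond, the C-bound zinc enolate 9 transmetalates and reductive elimination joins the fully substituted C4 to sp2 C5 (Negishi-type α-alkenylation of an ester, the Reformatsky-reagent variant of Pd-catalysed ester α-arylation), and t-BuOK then turns the tert-butyl propanoate arm into its enolate, whose C2 attacks the C3 methyl ester and expels methoxide (Dieckmann condensation). Ring A closes at C2–C3 in a 6-exo-trig mode and in one direction only, because C4 bears no hydrogen, and the condensation is driven by deprotonation of the new β-keto ester. No lasting stereocentre is formed: C2 is enolised and loses its carboxyl in step 7, C10 is not touched, and C5 stays sp2 so that the ring fusion is set later by hydrogenation and not by this closure. The step needs chemoselectivity for the Pd–alkenyl over the C9 ketone and the tert-butyl ester, which the weakly basic, weakly nucleophilic zinc enolate and the quaternary C10 and tertiary C8 flanking C9 should secure. In the base stage the C8 ketone enolate has no productive acyl acceptor (attack on C3 would need a bridgehead alkene and the tert-butyl ester is unreactive), so only the C2 enolate condenses.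

Step 7
Reactants: 11 tert-butyl 4,4,8,10β-tetramethyl-3,9-dioxodecal-5-ene-2-carboxylate
Product: 12 4,4,8,10β-tetramethyldecal-5-ene-3,9-dione (C8 epimers)
Conditions: TFA, CH2Cl2, 0 °C → rt; then toluene, 80 °C
Reagents that add atoms: none
Why: acidolysis of the tert-butyl β-keto ester and decarboxylation of the β-keto acid remove the helper carboxyl from C2; the β,γ-enone cannot move into conjugation because C4 is quaternary.

Step 8
Reactants: 12 4,4,8,10β-tetramethyldecal-5-ene-3,9-dione
Product: 14 4,4,8α,10β-tetramethyl-5α-decalin-3,9-dione, via C8-epimeric trans-diketone 13 (not isolated)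
Conditions: H2 (4 atm), 10% Pd/C, EtOAc, rt; then K2CO3 (cat.), MeOH, rt
Reagents that add atoms: none
Why: heterogeneous hydrogenation should deliver hydrogen to C5=C6 from the α-face, opposite the axial C10 methyl (as is usual for 4,4,10-trimethyl-Δ5-octalones), which sets the trans ring fusion; carbonate then equilibrates C8 to the equatorial 8α-methyl, away from the 1,3-diaxial clash with the C10 methyl.

Step 9
Reactants: 14 4,4,8α,10β-tetramethyl-5α-decalin-3,9-dione
Product: 15 3β-hydroxy-4,4,8α,10β-tetramethyl-5α-decalin-9-one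
Conditions: NaBH4, EtOH, −20 °C
Reagents that add atoms: none
Why: borohydride should reduce the C3 ketone in preference to the C9 ketone, which is flanked by quaternary C10 and tertiary C8; axial (α-face) hydride attack, anti to the axial 4β-methyl, gives the equatorial 3β-alcohol as is usual for 4,4-dimethyl-3-ketones.

Step 10
Reactants: 15 3β-hydroxy-4,4,8α,10β-tetramethyl-5α-decalin-9-one
Product: 16 4,4,8α,10β-tetramethyl-9-methylene-5α-decalin-3β-ol
Conditions: Ph3PCH3Br, KOtBu (both in excess), toluene, 90 °C
Reagents that add atoms: methyltriphenylphosphonium bromide, C[P+](c1ccccc1)(c1ccccc1)c1ccccc1.[Br-]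
Why: Wittig methylenation at elevated temperature converts the hindered C9 ketone into the exocyclic alkene; the C3 alkoxide is a spectator and C8 stays in its stable configuration under the basic conditions.

Step 11
Reactants: 16 4,4,8α,10β-tetramethyl-9-methylene-5α-decalin-3β-ol
Product: 17 4,4,8α,10β-tetramethyl-5α-decalin-9-spiro-oxiran-3β-ol (oxirane oxygen α; its CH2, C11, β)
Conditions: mCPBA, NaHCO3, CH2Cl2, 0 °C
Reagents that add atoms: 3-chloroperbenzoic acid, OOC(=O)c1cccc(Cl)c1
Why: Prilezhaev epoxidation of the exocyclic alkene from the α-face, anti to the axial C10 methyl on the neighbouring carbon, should place oxygen α and C11 β at C9, which is the configuration of the tertiary carbinol of the target.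

Step 12
Reactants: 17 4,4,8α,10β-tetramethyl-5α-decalin-9-spiro-oxiran-3β-ol
Product: 18 9β-vinyl-4,4,8α,10β-tetramethyl-5α-decalin-3β,9α-diol
Conditions: Me3S+ I− (6 equiv), n-BuLi (5.5 equiv), THF, −10 °C → rt
Reagents that add atoms: trimethylsulfonium iodide, C[S+](C)C.[I-]
Why: dimethylsulfonium methylide opens the epoxide at its primary carbon C11 and a second equivalent of ylide eliminates dimethyl sulfide from the sulfonium alkoxide (one-carbon homologation of an epoxide to an allylic alcohol); the C9–O bond is never broken, so C9 keeps its configuration.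

Step 13
Reactants: 18 9β-vinyl-4,4,8α,10β-tetramethyl-5α-decalin-3β,9α-diol; 19 3-bromofuran-2(5H)-one
Product: 21 3β,9α-dihydroxylabd-13-en-16,15-olide, via B-alkyl-9-BBN borane 20 (not isolated)
Conditions: 9-BBN (3.5 equiv), THF, rt → 50 °C; then 19, PdCl2(dppf) (5 mol %), AsPh3, Cs2CO3, DMF/H2O, rt
Reagents that add atoms: none
Why: anti-Markovnikov hydroboration of the vinyl group and B-alkyl Suzuki–Miyaura coupling of the primary alkylborane with the α-bromo-butenolide join C12 to C13 and bring in the intact 2(5H)-furanone; no stereocentre is touched.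

Step 14
Reactants: 21 3β,9α-dihydroxylabd-13-en-16,15-olide
Product: 22 3β-acetoxy-9α-hydroxylabd-13-en-16,15-olide (CNP0117645.1)
Conditions: Ac2O, pyridine, DMAP (cat.), CH2Cl2, 0 °C → rt
Reagents that add atoms: acetic anhydride, CC(=O)OC(C)=O
Why: DMAP-catalysed acylation should distinguish the secondary equatorial 3β-hydroxyl from the hindered tertiary axial 9α-hydroxyl, so only C3 is acetylated.

**Compound list**

1 | 2-methylcyclohexane-1,3-dione | CC1C(=O)CCCC1=O | starting material
2 | tert-butyl acrylate | C=CC(=O)OC(C)(C)C | starting material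
3 | tert-butyl 3-(1-methyl-2,6-dioxocyclohexyl)propanoate | CC1(CCC(=O)OC(C)(C)C)C(=O)CCCC1=O | intermediate
4 | tert-butyl 3-[(1S,2S)-2-hydroxy-1-methyl-6-oxocyclohexyl]propanoate (hydroxyl cis to the arm) | CC(C)(C)OC(=O)CC[C@@]1(C)[C@@H](O)CCCC1=O | intermediate
5 | tert-butyl 3-[(1S,2S)-2-hydroxy-1,5-dimethyl-6-oxocyclohexyl]propanoate (C8 epimers) | CC(C)(C)OC(=O)CC[C@@]1(C)[C@@H](O)CCC(C)C1=O | intermediate
6 | tert-butyl 3-[(1S)-1,3-dimethyl-2,6-dioxocyclohexyl]propanoate (C8 epimers) | CC(C)(C)OC(=O)CC[C@@]1(C)C(=O)CCC(C)C1=O | intermediate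
7 | tert-butyl 3-[(1S)-1,5-dimethyl-6-oxo-2-(trifluoromethylsulfonyloxy)cyclohex-2-en-1-yl]propanoate (C8 epimers) | CC(C)(C)OC(=O)CC[C@@]1(C)C(OS(=O)(=O)C(F)(F)F)=CCC(C)C1=O | intermediate
8 | methyl 2-bromo-2-methylpropanoate | COC(=O)C(C)(C)Br | starting material
9 | bromo(1-methoxy-2-methyl-1-oxopropan-2-yl)zinc (Reformatsky zinc enolate) | COC(=O)C(C)(C)[Zn]Br | intermediate
10 | tert-butyl 3-[(1S)-2-(1-methoxy-2-methyl-1-oxopropan-2-yl)-1,5-dimethyl-6-oxocyclohex-2-en-1-yl]propanoate (C8 epimers) | CC(C)(C)OC(=O)CC[C@@]1(C)C(=CCC(C)C1=O)C(C)(C)C(=O)OC | intermediate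
11 | tert-butyl 4,4,8,10β-tetramethyl-3,9-dioxodecal-5-ene-2-carboxylate (C2 and C8 epimers, partly enolised) | O=C1C(C(=O)OC(C)(C)C)C[C@@]2(C)C(=CCC(C)C2=O)C1(C)C | intermediate
12 | 4,4,8,10β-tetramethyldecal-5-ene-3,9-dione (C8 epimers) | O=C1CC[C@@]2(C)C(=CCC(C)C2=O)C1(C)C | intermediate
13 | 4,4,8,10β-tetramethyl-5α-decalin-3,9-dione (C8 epimers) | O=C1CC[C@@]2(C)[C@@H](CCC(C)C2=O)C1(C)C | intermediate
14 | 4,4,8α,10β-tetramethyl-5α-decalin-3,9-dione | O=C1CC[C@@]2(C)[C@@H](CC[C@@H](C)C2=O)C1(C)C | intermediate
15 | 3β-hydroxy-4,4,8α,10β-tetramethyl-5α-decalin-9-one | O[C@H]1CC[C@@]2(C)[C@@H](CC[C@@H](C)C2=O)C1(C)C | intermediate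
16 | 4,4,8α,10β-tetramethyl-9-methylene-5α-decalin-3β-ol | O[C@H]1CC[C@@]2(C)[C@@H](CC[C@@H](C)C2=C)C1(C)C | intermediate
17 | 4,4,8α,10β-tetramethyl-5α-decalin-9-spiro-oxiran-3β-ol (O α, C11 β) | O[C@H]1CC[C@@]2(C)[C@@H](CC[C@@H](C)[C@]2(O3)C3)C1(C)C | intermediate
18 | 9β-vinyl-4,4,8α,10β-tetramethyl-5α-decalin-3β,9α-diol | O[C@H]1CC[C@@]2(C)[C@@H](CC[C@@H](C)[C@]2(O)C=C)C1(C)C | intermediate
19 | 3-bromofuran-2(5H)-one | BrC1=CCOC1=O | starting material
20 | 9-[2-(3β,9α-dihydroxy-4,4,8α,10β-tetramethyl-5α-decalin-9β-yl)ethyl]-9-borabicyclo[3.3.1]nonane | O[C@H]1CC[C@@]2(C)[C@@H](CC[C@@H](C)[C@]2(O)CCB3C4CCCC3CCC4)C1(C)C | intermediate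
21 | 3β,9α-dihydroxylabd-13-en-16,15-olide (8α-methyl) | O[C@H]1CC[C@@]2(C)[C@@H](CC[C@@H](C)[C@]2(O)CCC2=CCOC2=O)C1(C)C | intermediate
22 | 3β-acetoxy-9α-hydroxylabd-13-en-16,15-olide (CNP0117645.1) | CC(=O)O[C@H]1CC[C@@]2(C)[C@@H](CC[C@@H](C)[C@]2(O)CCC2=CCOC2=O)C1(C)C | target

**Count and risks**

Total steps: 14. Longest linear sequence: 14 steps (from 1; compounds 2, 8 and 19 are bought).

Step 6 is the most exposed. Transmetalation and reductive elimination between a fully substituted zinc enolate and an alkenyl–palladium flanked by a quaternary carbon may be too slow, so that loss of the triflate by reduction or enolate homocoupling takes over. Fallback: from 6, a classical Reformatsky addition of the zinc enolate 9 (8, Zn, THF, reflux) to the less hindered C5 ketone should give the β-hydroxy diester tert-butyl 3-[(1S)-2-hydroxy-2-(1-methoxy-2-methyl-1-oxopropan-2-yl)-1,5-dimethyl-6-oxocyclohexyl]propanoate F1. Dehydration (SOCl2, pyridine, 0 °C), which can only go towards C6, would give 10 as an isolated compound, and t-BuOK in THF would close it to 11, where the route is rejoined.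

Step 12 may fail because the ylide has to attack a primary epoxide carbon next to the crowded C9; base-induced isomerisation of the epoxide by removal of the C8 hydrogen, or no reaction, could win. Fallback: from 17, copper-catalysed opening with allenylmagnesium bromide should give the homopropargylic alcohol 9β-(but-3-ynyl)-4,4,8α,10β-tetramethyl-5α-decalin-3β,9α-diol F2. Its acetylide (excess n-BuLi) and paraformaldehyde would give 9β-(5-hydroxypent-3-ynyl)-4,4,8α,10β-tetramethyl-5α-decalin-3β,9α-diol F3. Red-Al followed by iodine would give 9β-[(Z)-5-hydroxy-3-iodopent-3-enyl]-4,4,8α,10β-tetramethyl-5α-decalin-3β,9α-diol F4, and palladium-catalysed carbonylative lactonisation (CO, PdCl2(PPh3)2, K2CO3, THF) would close the butenolide and return to 21, so that step 13 is bypassed as well.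

Step 13 may fail through base-mediated decomposition of the α-bromobutenolide, or through protodeboronation of the alkylborane, outrunning the cross-coupling. Fallback: from 18, hydroboration–oxidation (9-BBN, then NaBO3) should give 9β-(2-hydroxyethyl)-4,4,8α,10β-tetramethyl-5α-decalin-3β,9α-diol F5. Selective oxidation of the primary alcohol (TEMPO, PhI(OAc)2) would give (3β,9α-dihydroxy-4,4,8α,10β-tetramethyl-5α-decalin-9β-yl)acetaldehyde F6. Horner–Wadsworth–Emmons olefination with diethyl (2-oxooxolan-3-yl)phosphonate (LiCl, DBU, MeCN) would give (E)-3-[2-(3β,9α-dihydroxy-4,4,8α,10β-tetramethyl-5α-decalin-9β-yl)ethylidene]oxolan-2-one F7, and RhCl3-catalysed migration of the exocyclic double bond into the ring (EtOH, reflux) would return to 21.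

**Further compounds**

F1 | step 6 | tert-butyl 3-[(1S)-2-hydroxy-2-(1-methoxy-2-methyl-1-oxopropan-2-yl)-1,5-dimethyl-6-oxocyclohexyl]propanoate (C5 and C8 epimers) | CC(C)(C)OC(=O)CC[C@@]1(C)C(O)(CCC(C)C1=O)C(C)(C)C(=O)OC
F2 | step 12 | 9β-(but-3-ynyl)-4,4,8α,10β-tetramethyl-5α-decalin-3β,9α-diol | O[C@H]1CC[C@@]2(C)[C@@H](CC[C@@H](C)[C@]2(O)CCC#C)C1(C)C
F3 | step 12 | 9β-(5-hydroxypent-3-ynyl)-4,4,8α,10β-tetramethyl-5α-decalin-3β,9α-diol | O[C@H]1CC[C@@]2(C)[C@@H](CC[C@@H](C)[C@]2(O)CCC#CCO)C1(C)C
F4 | step 12 | 9β-[(Z)-5-hydroxy-3-iodopent-3-enyl]-4,4,8α,10β-tetramethyl-5α-decalin-3β,9α-diol | O[C@H]1CC[C@@]2(C)[C@@H](CC[C@@H](C)[C@]2(O)CC/C(I)=C/CO)C1(C)C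
F5 | step 13 | 9β-(2-hydroxyethyl)-4,4,8α,10β-tetramethyl-5α-decalin-3β,9α-diol | O[C@H]1CC[C@@]2(C)[C@@H](CC[C@@H](C)[C@]2(O)CCO)C1(C)C
F6 | step 13 | (3β,9α-dihydroxy-4,4,8α,10β-tetramethyl-5α-decalin-9β-yl)acetaldehyde | O[C@H]1CC[C@@]2(C)[C@@H](CC[C@@H](C)[C@]2(O)CC=O)C1(C)C
F7 | step 13 | (E)-3-[2-(3β,9α-dihydroxy-4,4,8α,10β-tetramethyl-5α-decalin-9β-yl)ethylidene]oxolan-2-one | O[C@H]1CC[C@@]2(C)[C@@H](CC[C@@H](C)[C@]2(O)C/C=C3\CCOC3=O)C1(C)C
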